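| flask | starting material | gas phase | protic impurity | remark | time |
|---|---|---|---|---|---|
| cedar | 2 M | 200 mM (held) | 1.5 M | run made earlier |  |
| flask | 3.0 M | 200 mM (held) | 1.50 M |  | 12 h |

cedar run (percent of the starting material charged)

| time / h | target / % | crystals / % |
|---|---|---|
| 1.00 | 4.8 | 0.3 |
| 2.50 | 13.9 | 6.3 |
| 6.00 | 29.0 | 22.2 |
| 15.0 | 44.0 | 42.7 |

(scatter of a reading: 0.5 percentage points)

1. target and crystals together at 12 h, in percent of the starting material charged
2. concentration of dissolved gas in solution at 12 h, in percent of saturation

- amounts and yields of target count crystals too
- given per volume of solution although it is solid: crystals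
- at the start none of the gas is dissolved
- steps thought possible: crystals <-> target; starting material + protic impurity -> quenched substrate; target -> over-reaction product; starting material + dissolved gas -> target; gas phase <-> dissolved gas; dissolved gas + target -> over-reacted product

1. No rate constant is given for any step, so I reckon from the cedar curve itself; amounts of target count crystals, so its target column is already the sum asked for in y.

2. My bench rule is to carry cedar's percent-of-charge curve over to the flask, which is a rule of thumb and asks at least that [dissolved gas] and [protic impurity] stay as in cedar, the loss of starting material then being pseudo-first-order.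

3. The border is a ratio: protic impurity per starting material is 50.0% in the flask, less than the 75.0% in cedar, so quenching the same share of the charge would use a larger share of the flask's impurity than of cedar's, [protic impurity] would not follow cedar's course, and the rule stays an estimate.

4. I replace the cedar curve from 6.00 h to 15.0 h by its mean yield rate, the rise in yield per hour between two readings, 0.0167 h⁻¹, which puts the flask at 39.0% by 12 h.

5. That straight line lies under a bending curve: the bracket before it rose at 0.0431 h⁻¹, and this bend gives a sag of 3.8 percentage points, so I commit to the midpoint between the line and the line raised by that sag, 40.9%, and offer no figure for the gas.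

6. The forecast gives 43% and 90%, saying “I read the target column as the total”.

7. The flask gives 41.9% and 86.7%.

    crystals ⇌ target, rate k1*(cs1 - [target]) while solid is left; crystals form when [target] > cs1 (solubility = 31.0 mM, k = 0.680 h⁻¹)
    starting material + protic impurity → quenched substrate (k = 0.0640 M⁻¹ h⁻¹)
    target → over-reaction product (k = 0.0210 h⁻¹)
    starting material + dissolved gas → target (k = 0.580 M⁻¹ h⁻¹)
    gas phase ⇌ dissolved gas, rate k5*(csat - [dissolved gas]) (kL = 2.60 h⁻¹)
    dissolved gas + target → over-reacted product (k = 0.310 M⁻¹ h⁻¹)

Changing the amount of starting material alone moves cedar's yield at its last reading from 45.0% to 46.2%. Around 12 h the flask's yield moves by 5 points at 9.47 h and again at 15.7 h, a mean rate of 0.0161 h⁻¹ against the 0.0167 h⁻¹ taken from cedar. Cedar's earlier mean rate, 0.0431 h⁻¹, carried from 2.50 h to 3.0 h, gives 16.1%, and the flask read at that time holds 15.4%.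

The earlier runs and the new flask are simulated from invented constants, and the scatter is random.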